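**Plan**
1. Numbering: daucane (C1 angular C–CH3, C4 C(OH)i-Pr, C5 ring-fusion CH, C6 CH–O, C7 CH2, C8 C(OH)CH3 with methyl C14, C9=C10). β is the face of the C1 methyl; ring A is the cyclopentane, ring B the cycloheptene.
2. Cuts: first the ester C6–O bond; then C8(OH)–C14H3 is read back through the 8,14-epoxide to an exocyclic C8=C14 methylene; then C8–C9 and C6–C7 are cut together. This removes C7–C8–C14 as allene and leaves ring A with a (Z)-2-iodoethenyl group on C1 and a formyl group on C5.
3. Enabling feature: in ring B the C6 carbinol is homoallylic to C8, and C8 is a branch carbon (C14) flanked by the C7 methylene and the C9=C10 alkene. This 2-alkenyl-allyl carbinol array is what an allene gives when it inserts between an alkenylpalladium (C9) and an aldehyde (C6).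
4. Forward: ring A is built from 3-methylcyclopent-2-enone (C1, then C5/C6, then C4) and the C1 arm is turned into the Z-iodoalkene. Ring B is then closed in one palladium/indium three-component event, followed by C8–OH, the ester and desilylation.
5. Stereochemistry: C1 by catalyst-controlled conjugate addition; C5 anti to the bulky C1 alkenylsilane; C4 by addition anti to the C5 arm; C6 in the ring closure under control of C5; C8 by oxygen delivery from the C6 hydroxyl.

Key step: step 8

Remark: the C-numbers in the Why lines are daucane numbers of the target, also for the monocyclic intermediates; 11 and 17 are taken as commercial; the chiral NHC precursor is used as the enantiomer that gives (S)-3.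

**Step 1**
Reactants: 1 3-methylcyclopent-2-en-1-one
Product: 3 (S)-3-methyl-1-(trimethylsilyloxy)-3-[1-(trimethylsilyl)ethenyl]cyclopent-1-ene, via aluminium enolate 2 (not isolated)
Conditions: ethynyltrimethylsilane, i-Bu2AlH, hexanes/THF, 55 °C; then 1, Cu(OTf)2 (5 mol %), chiral sulfonate-bearing imidazolinium salt (NHC precursor, 5 mol %), THF, −78 °C; then TMSOTf, −78 → 0 °C
Reagents that add atoms: diisobutyl[1-(trimethylsilyl)ethenyl]aluminium C=C([Si](C)(C)C)[Al](CC(C)C)CC(C)C (made in the flask from ethynyltrimethylsilane C#C[Si](C)(C)C and i-Bu2AlH); trimethylsilyl trifluoromethanesulfonate C[Si](C)(C)OS(=O)(=O)C(F)(F)F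
Why: Copper-catalysed enantioselective conjugate addition of a silyl-substituted alkenylaluminium to a β-substituted cyclopentenone should set the C1 quaternary centre under control of the chiral NHC–copper catalyst, and O-silylation of the regiodefined enolate 2 fixes the C4=C5 enol ether for the next step.

**Step 2**
Reactants: 3 (S)-3-methyl-1-(trimethylsilyloxy)-3-[1-(trimethylsilyl)ethenyl]cyclopent-1-ene
Product: 4 (2S,3S)-2-(dimethoxymethyl)-3-methyl-3-[1-(trimethylsilyl)ethenyl]cyclopentan-1-one
Conditions: HC(OMe)3, BF3·OEt2, CH2Cl2, −78 °C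
Reagents that add atoms: trimethyl orthoformate COC(OC)OC
Why: Mukaiyama-type addition of the silyl enol ether to the dimethoxycarbenium ion installs C6 at the aldehyde oxidation level, and the electrophile should approach C5 anti to the bulky 1-silylvinyl group so that C6 ends cis to the C1 methyl.

**Step 3**
Reactants: 4 (2S,3S)-2-(dimethoxymethyl)-3-methyl-3-[1-(trimethylsilyl)ethenyl]cyclopentan-1-one
Product: 5 (1R,2R,3S)-2-(dimethoxymethyl)-3-methyl-1-(propan-2-yl)-3-[1-(trimethylsilyl)ethenyl]cyclopentan-1-ol
Conditions: i-PrMgCl, CeCl3, THF, −78 → 0 °C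
Reagents that add atoms: isopropylmagnesium chloride CC(C)[Mg]Cl
Why: Organocerium 1,2-addition suppresses enolisation of the hindered ketone, and the isopropyl group should enter anti to the adjacent C5 acetal arm, which places the C4 hydroxyl on the β face, cis to C6.

**Step 4**
Reactants: 5 (1R,2R,3S)-2-(dimethoxymethyl)-3-methyl-1-(propan-2-yl)-3-[1-(trimethylsilyl)ethenyl]cyclopentan-1-ol
Product: 6 (1R,2R,3S)-2-(dimethoxymethyl)-3-(1-iodoethenyl)-3-methyl-1-(propan-2-yl)cyclopentan-1-ol
Conditions: NIS, MeCN/ClCH2CN (4:1), 0 °C → rt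
Reagents that add atoms: N-iodosuccinimide O=C1CCC(=O)N1I
Why: Iododesilylation of the 1,1-disubstituted vinylsilane is an ipso substitution through a β-silyl-stabilised iodonium ion and should give the 2-iodo-1-alkene without touching the acetal or any stereocentre.

**Step 5**
Reactants: 6 (1R,2R,3S)-2-(dimethoxymethyl)-3-(1-iodoethenyl)-3-methyl-1-(propan-2-yl)cyclopentan-1-ol
Product: 8 (1R,2R,3S)-2-(dimethoxymethyl)-3-(iodoethynyl)-3-methyl-1-(propan-2-yl)cyclopentan-1-ol, via lithium acetylide 7 (not isolated)
Conditions: LiN(i-Pr)2 (3.2 equiv), THF, −78 → 0 °C; then I2, −78 °C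
Reagents that add atoms: iodine II
Why: Base-induced anti dehydroiodination of the 2-iodo-1-alkene gives the terminal alkyne, the excess amide converts it into acetylide 7, and iodine then iodinates the acetylide carbon, with no stereocentre involved.

**Step 6**
Reactants: 8 (1R,2R,3S)-2-(dimethoxymethyl)-3-(iodoethynyl)-3-methyl-1-(propan-2-yl)cyclopentan-1-ol
Product: 9 (1R,2R,3S)-2-(dimethoxymethyl)-3-[(Z)-2-iodoethenyl]-3-methyl-1-(propan-2-yl)cyclopentan-1-ol
Conditions: 2-nitrobenzenesulfonohydrazide, Et3N, THF/i-PrOH, rt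
Reagents that add atoms: none
Why: Diimide reduction adds two hydrogens in a concerted syn fashion to the iodoalkyne and stops at the alkene, which fixes the Z geometry that the ring closure needs.

**Step 7**
Reactants: 9 (1R,2R,3S)-2-(dimethoxymethyl)-3-[(Z)-2-iodoethenyl]-3-methyl-1-(propan-2-yl)cyclopentan-1-ol
Product: 10 (1R,2S,5R)-2-[(Z)-2-iodoethenyl]-2-methyl-5-(propan-2-yl)-5-(triethylsilyloxy)cyclopentane-1-carbaldehyde
Conditions: TESOTf (4 equiv), 2,6-lutidine (6 equiv), CH2Cl2, −40 → 0 °C; then H2O
Reagents that add atoms: triethylsilyl trifluoromethanesulfonate CC[Si](CC)(CC)OS(=O)(=O)C(F)(F)F; water O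
Why: The silyl triflate with the hindered pyridine base silylates the tertiary alcohol and, in the same flask, cleaves the dimethyl acetal under non-acidic conditions on addition of water, so that C5 is not epimerised and the β-hydroxy aldehyde is never free.

**Step 8**
Reactants: 10 (1R,2S,5R)-2-[(Z)-2-iodoethenyl]-2-methyl-5-(propan-2-yl)-5-(triethylsilyloxy)cyclopentane-1-carbaldehyde; 11 allene (propa-1,2-diene)
Product: 14 4β-(triethylsilyloxy)dauca-8(14),9-dien-6α-ol, via allylpalladium iodide 12 (not isolated), via allylindium diiodide 13 (not isolated)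
Conditions: allene (1 atm), Pd(OAc)2 (10 mol %), P(2-furyl)3 (20 mol %), InI (1.5 equiv), DMF (0.01 M), 40–60 °C; aq. NH4Cl
Reagents that add atoms: none
Why: Proposed new method: zerovalent palladium (formed from Pd(OAc)2 and the phosphine) inserts into the C9–I bond of 10 with retention, the alkenylpalladium adds across allene 11 at the central carbon to make C8–C9 and the 2-dienyl allylpalladium iodide 12, InI reduces 12 to the nucleophilic allylindium 13, and 13 adds through its γ-carbon to the C6 aldehyde to make C6–C7. The closest known reaction type is palladium-catalysed allene insertion followed by indium-mediated Barbier allylation of an aldehyde, known as a three-component coupling of aryl or alkenyl halides and in ring-forming variants that give five- and six-membered carbinols, whereas closure of a seven-membered carbocycle from an alkenyl iodide that carries the aldehyde is not established. Ring B is the only ring closed, in a 7-exo-trig addition to the C6 carbonyl through a six-membered cyclic array (In, O, C6, C7, C8, C14) with allylic transposition. The new C6 stereocentre is controlled by C5 and its two quaternary neighbours: the forming ring forces C7 gauche to C1 and anti to C4, and of the two remaining sites on C6 the crowded one between the C1 methyl and the C4 silyloxy group should be taken by the aldehyde hydrogen and not by the metal-bound oxygen, which gives the 6α-carbinol (H6 anti to H5). The step needs allene insertion to precede carbonyl addition, which the substrate secures because direct attack of the alkenylpalladium on the aldehyde would close a trans-fused bicyclo[3.3.0]octene, and it needs the Z-iodoalkene from step 6 so that C9=C10 is cis in ring B. High dilution is used to hold back intermolecular allyl transfer.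

**Step 9**
Reactants: 14 4β-(triethylsilyloxy)dauca-8(14),9-dien-6α-ol
Product: 15 8α,14-epoxy-4β-(triethylsilyloxy)dauc-9-en-6α-ol
Conditions: VO(acac)2 (5 mol %), t-BuOOH, CH2Cl2, 0 °C
Reagents that add atoms: tert-butyl hydroperoxide CC(C)(C)OO
Why: Hydroxyl-directed vanadium-catalysed epoxidation of the homoallylic alcohol should deliver oxygen to the exocyclic C8=C14 bond from the face of the C6 hydroxyl, which sets C8 with its oxygen α and leaves the more remote ring alkene untouched.

**Step 10**
Reactants: 15 8α,14-epoxy-4β-(triethylsilyloxy)dauc-9-en-6α-ol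
Product: 16 4β-(triethylsilyloxy)dauc-9-ene-6α,8α-diol
Conditions: LiEt3BH, THF, 0 °C; then H2O
Reagents that add atoms: none
Why: Hydride opens the 2,2-disubstituted epoxide by SN2 attack at the unhindered CH2 (C14), which turns it into the C8 methyl and leaves the tertiary C8–O bond and its configuration intact.

**Step 11**
Reactants: 16 4β-(triethylsilyloxy)dauc-9-ene-6α,8α-diol; 17 4-[(tert-butyldimethylsilyl)oxy]benzoic acid
Product: 18 8α-hydroxy-4β-(triethylsilyloxy)dauc-9-en-6α-yl 4-[(tert-butyldimethylsilyl)oxy]benzoate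
Conditions: EDC, DMAP, CH2Cl2, rt
Reagents that add atoms: none
Why: Steglich esterification acylates the only secondary alcohol (C6) with retention, the tertiary C8 hydroxyl being unreactive and the C4 oxygen protected.

**Step 12**
Reactants: 18 8α-hydroxy-4β-(triethylsilyloxy)dauc-9-en-6α-yl 4-[(tert-butyldimethylsilyl)oxy]benzoate
Product: 19 (1R,4R,5S,6S,8R)-4β,8α-dihydroxydauc-9-en-6α-yl 4-hydroxybenzoate (target)
Conditions: HF·pyridine, pyridine, THF, 0 °C → rt
Reagents that add atoms: none
Why: Fluoride-driven desilylation cleaves the aryl silyl ether and the tertiary triethylsilyl ether under buffered conditions that should spare the benzoate and the tertiary allylic alcohol.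

**Compound list**
1 | 3-methylcyclopent-2-en-1-one | CC1=CC(=O)CC1 | starting material
2 | diisobutylaluminium enolate of (S)-3-methyl-3-[1-(trimethylsilyl)ethenyl]cyclopentanone (C4=C5 enolate; not isolated) | CC(C)C[Al](CC(C)C)OC1=C[C@@](C)(C(=C)[Si](C)(C)C)CC1 | intermediate
3 | (S)-3-methyl-1-(trimethylsilyloxy)-3-[1-(trimethylsilyl)ethenyl]cyclopent-1-ene | C[Si](C)(C)OC1=C[C@@](C)(C(=C)[Si](C)(C)C)CC1 | intermediate
4 | (2S,3S)-2-(dimethoxymethyl)-3-methyl-3-[1-(trimethylsilyl)ethenyl]cyclopentan-1-one | O=C1CC[C@](C)(C(=C)[Si](C)(C)C)[C@H]1C(OC)OC | intermediate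
5 | (1R,2R,3S)-2-(dimethoxymethyl)-3-methyl-1-(propan-2-yl)-3-[1-(trimethylsilyl)ethenyl]cyclopentan-1-ol | CC(C)[C@]1(O)CC[C@](C)(C(=C)[Si](C)(C)C)[C@H]1C(OC)OC | intermediate
6 | (1R,2R,3S)-2-(dimethoxymethyl)-3-(1-iodoethenyl)-3-methyl-1-(propan-2-yl)cyclopentan-1-ol | CC(C)[C@]1(O)CC[C@](C)(C(I)=C)[C@H]1C(OC)OC | intermediate
7 | dilithium alkoxide acetylide of (1R,2R,3S)-2-(dimethoxymethyl)-3-ethynyl-3-methyl-1-(propan-2-yl)cyclopentan-1-ol (not isolated) | CC(C)[C@]1(O[Li])CC[C@](C)(C#C[Li])[C@H]1C(OC)OC | intermediate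
8 | (1R,2R,3S)-2-(dimethoxymethyl)-3-(iodoethynyl)-3-methyl-1-(propan-2-yl)cyclopentan-1-ol | CC(C)[C@]1(O)CC[C@](C)(C#CI)[C@H]1C(OC)OC | intermediate
9 | (1R,2R,3S)-2-(dimethoxymethyl)-3-[(Z)-2-iodoethenyl]-3-methyl-1-(propan-2-yl)cyclopentan-1-ol | CC(C)[C@]1(O)CC[C@](C)(/C=C\I)[C@H]1C(OC)OC | intermediate
10 | (1R,2S,5R)-2-[(Z)-2-iodoethenyl]-2-methyl-5-(propan-2-yl)-5-(triethylsilyloxy)cyclopentane-1-carbaldehyde | CC(C)[C@]1(O[Si](CC)(CC)CC)CC[C@](C)(/C=C\I)[C@H]1C=O | intermediate
11 | allene (propa-1,2-diene) | C=C=C | starting material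
12 | 2-dienyl allylpalladium iodide from 10 and 11 (one σ-allyl form drawn, phosphine ligands omitted; not isolated) | CC(C)[C@]1(O[Si](CC)(CC)CC)CC[C@](C)(/C=C\C(=C)C[Pd]I)[C@H]1C=O | intermediate
13 | 2-dienyl allylindium diiodide from 12 (not isolated) | CC(C)[C@]1(O[Si](CC)(CC)CC)CC[C@](C)(/C=C\C(=C)C[In](I)I)[C@H]1C=O | intermediate
14 | 4β-(triethylsilyloxy)dauca-8(14),9-dien-6α-ol (trans-fused, 1β-methyl, 5α-H) | CC(C)[C@]1(O[Si](CC)(CC)CC)CC[C@]2(C)C=CC(=C)C[C@H](O)[C@H]21 | intermediate
15 | 8α,14-epoxy-4β-(triethylsilyloxy)dauc-9-en-6α-ol | CC(C)[C@]1(O[Si](CC)(CC)CC)CC[C@]2(C)C=C[C@@]3(CO3)C[C@H](O)[C@H]21 | intermediate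
16 | 4β-(triethylsilyloxy)dauc-9-ene-6α,8α-diol | CC(C)[C@]1(O[Si](CC)(CC)CC)CC[C@]2(C)C=C[C@](C)(O)C[C@H](O)[C@H]21 | intermediate
17 | 4-[(tert-butyldimethylsilyl)oxy]benzoic acid | CC(C)(C)[Si](C)(C)Oc1ccc(cc1)C(=O)O | starting material
18 | 8α-hydroxy-4β-(triethylsilyloxy)dauc-9-en-6α-yl 4-[(tert-butyldimethylsilyl)oxy]benzoate | CC(C)[C@]1(O[Si](CC)(CC)CC)CC[C@]2(C)C=C[C@](C)(O)C[C@H](OC(=O)c3ccc(O[Si](C)(C)C(C)(C)C)cc3)[C@H]21 | intermediate
19 | (1R,4R,5S,6S,8R)-4β,8α-dihydroxydauc-9-en-6α-yl 4-hydroxybenzoate | CC(C)[C@]1(O)CC[C@]2(C)C=C[C@](C)(O)C[C@H](OC(=O)c3ccc(O)cc3)[C@H]21 | target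

**Totals**
Total step count: 12. Longest linear sequence: 12 steps (1 to 19).

**Steps most likely to fail**

Step 8 (proposed method): the seven-membered closure of the allylindium may be outrun by intermolecular allyl transfer or by protodemetalation of the alkenylpalladium, and the two aldehyde faces may be less well differentiated than argued. Fallback: from 10, an indium-mediated Barbier reaction with 2,3-dibromopropene (indium powder, THF/H2O) would give the 2-bromoallyl carbinol (1S)-3-bromo-1-[(1S,2S,5R)-2-[(Z)-2-iodoethenyl]-2-methyl-5-(propan-2-yl)-5-(triethylsilyloxy)cyclopentyl]but-3-en-1-ol F1. An intramolecular Stille–Kelly coupling of its alkenyl iodide with its alkenyl bromide ((Me3Sn)2, Pd(PPh3)4, dioxane, 100 °C) would then form C8–C9 and return to the route at 14.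

Step 3: enolisation or β-hydride reduction of the hindered ketone may compete with addition, and the bulky alkenylsilane on the α face may erode the facial preference. Fallback: from 4, addition of prop-1-en-2-ylmagnesium bromide with CeCl3 (an sp2 nucleophile that is less basic and does not act as a hydride donor) would give the isopropenyl carbinol (1S,2R,3S)-2-(dimethoxymethyl)-3-methyl-1-(prop-1-en-2-yl)-3-[1-(trimethylsilyl)ethenyl]cyclopentan-1-ol F2. Hydrogenation of its isopropenyl group directed by the tertiary hydroxyl ([Ir(cod)(PCy3)(py)]PF6, H2, CH2Cl2) would return to the route at 5.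

Step 9: the oxidant may attack the ring alkene or the diene without direction from the hydroxyl, and the vinyl epoxide may open or rearrange on the Lewis acidic vanadium. Fallback: from 14, the C6 hydroxyl would be converted (Boc2O, DMAP) into the carbonate 4β-(triethylsilyloxy)dauca-8(14),9-dien-6α-yl tert-butyl carbonate F3. Iodine monobromide at −80 °C would induce carbonate cyclisation onto C8 to give the six-membered iodo carbonate 14-iodo-4β-(triethylsilyloxy)dauc-9-ene-6α,8α-diyl carbonate F4, in which the ring fixes the 6,8-cis relation. Bu3SnH/AIBN would remove the iodine to give 4β-(triethylsilyloxy)dauc-9-ene-6α,8α-diyl carbonate F5, and K2CO3 in methanol would release the diol and return to the route at 16, replacing steps 9 and 10.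

**Further compounds**
F1 | step 8 | (1S)-3-bromo-1-[(1S,2S,5R)-2-[(Z)-2-iodoethenyl]-2-methyl-5-(propan-2-yl)-5-(triethylsilyloxy)cyclopentyl]but-3-en-1-ol | CC(C)[C@]1(O[Si](CC)(CC)CC)CC[C@](C)(/C=C\I)[C@H]1[C@@H](O)CC(Br)=C
F2 | step 3 | (1S,2R,3S)-2-(dimethoxymethyl)-3-methyl-1-(prop-1-en-2-yl)-3-[1-(trimethylsilyl)ethenyl]cyclopentan-1-ol | CC(=C)[C@]1(O)CC[C@](C)(C(=C)[Si](C)(C)C)[C@H]1C(OC)OC
F3 | step 9 | 4β-(triethylsilyloxy)dauca-8(14),9-dien-6α-yl tert-butyl carbonate | CC(C)[C@]1(O[Si](CC)(CC)CC)CC[C@]2(C)C=CC(=C)C[C@H](OC(=O)OC(C)(C)C)[C@H]21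
F4 | step 9 | 14-iodo-4β-(triethylsilyloxy)dauc-9-ene-6α,8α-diyl carbonate | CC(C)[C@]1(O[Si](CC)(CC)CC)CC[C@]2(C)C=C[C@@]3(CI)C[C@H](OC(=O)O3)[C@H]21
F5 | step 9 | 4β-(triethylsilyloxy)dauc-9-ene-6α,8α-diyl carbonate | CC(C)[C@]1(O[Si](CC)(CC)CC)CC[C@]2(C)C=C[C@@]3(C)C[C@H](OC(=O)O3)[C@H]21
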